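**Plan**

- Retrosynthesis: the bond from the carbinol carbon C7 to ring A (3,4,5-trimethoxyphenyl) is cut first, then the ether bond from C8 to O4' of ring B (4-allyl-2,6-dimethoxyphenoxy); three commercial pieces remain.
- Forward: the ring B phenol is joined to a lactate (C8–O bond, Mitsunobu), the ester is lowered to the aldehyde, and ring A is added last as an aryl Grignard reagent to C7=O; both arenes are bought, no ring is built.
- Stereochemistry: C8 (S) comes from methyl (R)-lactate by one SN2 inversion; C7 (S) is set during the fragment union by 1,2-induction from C8 through a magnesium chelate, which gives the threo pair.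
- Enabling feature: the C7 carbonyl oxygen and the C8 ether oxygen O4' are 1,2-related, and O4' is twisted out of conjugation by the C3' and C5' methoxy groups of ring B, so O4' and one of these methoxy oxygens can hold magnesium in two fused five-membered chelate rings.
- The aldehyde is the only helper oxidation level and the chelate the only temporary ring; both disappear in the key step, so nothing has to be removed afterwards.

Key step: step 3

Remark: the phenol, the (R)-lactate ester and the aryl bromide are taken as commercial; the aldehyde is assumed to be configurationally stable only when kept cold and used crude at once.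

**Step 1**
Reactants: 1 4-allyl-2,6-dimethoxyphenol (methoxyeugenol); 2 methyl (R)-lactate
Product: 3 methyl (S)-2-(4-allyl-2,6-dimethoxyphenoxy)propanoate
Conditions: PPh3, DIAD, THF, 0 °C to rt
Reagents that add atoms: none
Why: Mitsunobu etherification, in which the phenol displaces the phosphonium-activated secondary hydroxyl of the lactate by SN2 with inversion, so the (R)-lactate centre becomes the (S)-configured C8 while the allyl group and the methyl ethers stay untouched.

**Step 2**
Reactants: 3 methyl (S)-2-(4-allyl-2,6-dimethoxyphenoxy)propanoate
Product: 5 (S)-2-(4-allyl-2,6-dimethoxyphenoxy)propanal, via diisobutylaluminium methyl hemiacetalate 4 (not isolated)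
Conditions: i-Bu2AlH (1.1 equiv), CH2Cl2, −78 °C; MeOH, then aq. potassium sodium tartrate, 0 °C; crude 5 used at once
Reagents that add atoms: none
Why: Partial reduction of an α-alkoxy ester with i-Bu2AlH, in which the tetrahedral aluminium hemiacetal is held by chelation to the C8 oxygen at −78 °C and releases the aldehyde only on work-up, so over-reduction is avoided and C8, never exposed to base, should keep its S configuration.

**Step 3**
Reactants: 5 (S)-2-(4-allyl-2,6-dimethoxyphenoxy)propanal; 6 5-bromo-1,2,3-trimethoxybenzene
Product: 9 (1S,2S)-2-(4-allyl-2,6-dimethoxyphenoxy)-1-(3,4,5-trimethoxyphenyl)propan-1-ol, via 3,4,5-trimethoxyphenylmagnesium bromide 7 (not isolated), via bromomagnesium carbinolate 8 (not isolated)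
Conditions: 6, Mg turnings, I2 (cat.), Et2O–toluene, reflux; then added to 5 precomplexed with MgBr2·OEt2 (2–3 equiv), CH2Cl2, −78 °C; sat. aq. NH4Cl
Reagents that add atoms: none
Why: Magnesium inserts into the C–Br bond of 6 to give the aryl Grignard reagent 7, which transfers its aryl group to the carbonyl carbon of 5 held as a MgBr2 chelate, giving alkoxide 8 and, after protonation, 9. The closest known reaction type is the Cram-chelate (chelation-controlled) Grignard addition to α-alkoxy aldehydes. No ring of the target is closed; the only ring formed is the transient chelate, a five-membered O=C7–C8–O4'–Mg ring fused to a second five-membered ring through a ring B methoxy oxygen. The new stereocentre C7 is controlled by C8: in the chelate C7=O and C8–O4' are syn-coplanar, the C8 methyl covers the Re face of the aldehyde, and the aryl group enters on the Si face next to the C8 hydrogen, which should give 7S and hence the threo (7S,8S) pair. The step needs facial selectivity for the chelate pathway over the open Felkin–Anh pathway (which would lead to the erythro isomer) and addition over enolisation of the labile aldehyde; the first is secured by the non-coordinating solvent, excess MgBr2 and the basic, twisted O4' flanked by two methoxy donors, the second by the low basicity of the aryl Grignard reagent at −78 °C.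

**Compound list**

1 | 4-allyl-2,6-dimethoxyphenol (methoxyeugenol) | C=CCc1cc(OC)c(O)c(OC)c1 | starting material
2 | methyl (R)-lactate, methyl (2R)-2-hydroxypropanoate | C[C@@H](O)C(=O)OC | starting material
3 | methyl (S)-2-(4-allyl-2,6-dimethoxyphenoxy)propanoate | C=CCc1cc(OC)c(O[C@@H](C)C(=O)OC)c(OC)c1 | intermediate
4 | diisobutylaluminium methyl hemiacetalate, [(2S)-2-(4-allyl-2,6-dimethoxyphenoxy)-1-methoxypropoxy]diisobutylaluminium, hemiacetal carbon not defined | C=CCc1cc(OC)c(O[C@@H](C)C(OC)O[Al](CC(C)C)CC(C)C)c(OC)c1 | intermediate
5 | (S)-2-(4-allyl-2,6-dimethoxyphenoxy)propanal | C=CCc1cc(OC)c(O[C@@H](C)C=O)c(OC)c1 | intermediate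
6 | 5-bromo-1,2,3-trimethoxybenzene | COc1cc(Br)cc(OC)c1OC | starting material
7 | 3,4,5-trimethoxyphenylmagnesium bromide | COc1cc([Mg]Br)cc(OC)c1OC | intermediate
8 | bromomagnesium (1S,2S)-2-(4-allyl-2,6-dimethoxyphenoxy)-1-(3,4,5-trimethoxyphenyl)propan-1-olate | C=CCc1cc(OC)c(O[C@@H](C)[C@@H](O[Mg]Br)c2cc(OC)c(OC)c(OC)c2)c(OC)c1 | intermediate
9 | (1S,2S)-2-(4-allyl-2,6-dimethoxyphenoxy)-1-(3,4,5-trimethoxyphenyl)propan-1-ol, threo | C=CCc1cc(OC)c(O[C@@H](C)[C@@H](O)c2cc(OC)c(OC)c(OC)c2)c(OC)c1 | target

**Totals**

Total step count: 3. Longest linear sequence: 3 steps (1 and 2 to 3, to 5, to 9); bromide 6 enters in the last step.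

**Steps most likely to fail**

Step 3: the chelate may be broken up by donor solvent so that the open Felkin–Anh pathway competes and facial selectivity is poor, and the Grignard reagent may enolise the aldehyde and epimerise C8. The fallback sets out from 3 and forms the same bond at the ketone oxidation level. Ester 3 would be converted with MeNH(OMe)·HCl and i-PrMgCl in THF at −20 °C into the Weinreb amide (S)-2-(4-allyl-2,6-dimethoxyphenoxy)-N-methoxy-N-methylpropanamide F1. Acylation of 7 with F1 in THF at 0 °C should give the ketone (S)-2-(4-allyl-2,6-dimethoxyphenoxy)-1-(3,4,5-trimethoxyphenyl)propan-1-one F2. Reduction with the bulky, non-chelating LiBH(s-Bu)3 in THF at −78 °C should deliver hydride under Felkin–Anh control (C8–O4' anti to the incoming hydride), which leads to the threo alcohol, and the route is rejoined at 9.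

Step 2: reduction may run past the aldehyde stage, and the α-aryloxy aldehyde may epimerise during work-up or on standing. The fallback sets out from 3: full reduction with LiAlH4 in THF at 0 °C would give the configurationally stable alcohol (S)-2-(4-allyl-2,6-dimethoxyphenoxy)propan-1-ol F3, which can be stored and purified. Oxidation with Dess–Martin periodinane and NaHCO3 in CH2Cl2 at 0 °C, under non-basic conditions just before use, comes back to the route at 5.

Step 1: SN2 attack of the di-ortho-substituted phenol on the phosphonium-activated lactate may be slow, so that elimination of the activated lactate or alkylation of the hydrazide takes over and inversion is incomplete. The fallback sets out from 2: Tf2O and 2,6-lutidine in CH2Cl2 at −78 °C would give the triflate methyl (R)-2-(trifluoromethylsulfonyloxy)propanoate F4. Displacement by the potassium phenoxide of 1 (K2CO3, MeCN, −20 to 0 °C) should proceed with inversion and comes back to the route at 3.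

**Further compounds**

F1 | step 3 | (S)-2-(4-allyl-2,6-dimethoxyphenoxy)-N-methoxy-N-methylpropanamide | C=CCc1cc(OC)c(O[C@@H](C)C(=O)N(C)OC)c(OC)c1
F2 | step 3 | (S)-2-(4-allyl-2,6-dimethoxyphenoxy)-1-(3,4,5-trimethoxyphenyl)propan-1-one | C=CCc1cc(OC)c(O[C@@H](C)C(=O)c2cc(OC)c(OC)c(OC)c2)c(OC)c1
F3 | step 2 | (S)-2-(4-allyl-2,6-dimethoxyphenoxy)propan-1-ol | C=CCc1cc(OC)c(O[C@@H](C)CO)c(OC)c1
F4 | step 1 | methyl (R)-2-(trifluoromethylsulfonyloxy)propanoate | C[C@@H](OS(=O)(=O)C(F)(F)F)C(=O)OC
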